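**Plan**

- Retrosynthesis: the flavanone is cut at C2–C3 (ring C), then at the O1–C2 ether bond, which separates a phloroacetophenone diazomethyl ketone from a flavone-bearing benzylic alcohol. The flavone half is cut at the biaryl bond C8–C3' and at its own ring C (via a chalcone).
- Enabling feature: flavanone C2 is a benzylic carbon bound to ring oxygen O1, so in an O1–CH2–aryl ether its C–H bonds are activated toward insertion by a carbenoid generated at C3, next to the C4 carbonyl.
- Forward: flavone rings A and C arise from 2,4,6-trihydroxyacetophenone and 4-methoxybenzaldehyde with iodine at C8. Suzuki coupling attaches ring B of the future flavanone, Mitsunobu etherification adds the silylated phloroacetophenone, and diazo transfer followed by C–H insertion closes flavanone ring C last. Desilylation and hydrogenolysis finish the route.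
- Stereochemistry: the only stereocentre, C2 (S), is created in the insertion, where the chiral dirhodium carboxylate selects one of the two enantiotopic benzylic hydrogens. All later steps are non-basic, so it is retained.

Key step: step 12

Assumption: the enantiomer of Rh2(PTTL)4 used is the one that delivers the (2S) product; the sense of induction for this substrate is not predictable with confidence, and the choice between the two mirror-image catalysts is fixed in a first screen.
Remark: triisopropylsilyl ethers are placed on O5 and O7 because smaller aryl silyl ethers ortho and para to a ketone are prone to base cleavage and to O-to-O silyl transfer onto the enolate during diazo transfer.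
Remark: the C8–C3' biaryl axis has no descriptor in the target and is treated as freely rotating, so rotamers of the benzylated intermediates have no stereochemical consequence.

**Route**

Step 1
Reactants: 1 2,4,6-trihydroxyacetophenone
Product: 2 1-[2,4-bis(benzyloxy)-6-hydroxyphenyl]ethan-1-one
Conditions: BnBr (2.1 equiv), K2CO3, DMF, rt
Reagents that add atoms: benzyl bromide, BrCc1ccccc1
Why: Williamson etherification, in which the two phenols not held in the hydrogen bond to the acetyl carbonyl react first, so two equivalents of benzyl bromide should stop at the 4,6-dibenzyl ether and leave the chelated OH free.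

Step 2
Reactants: 2 1-[2,4-bis(benzyloxy)-6-hydroxyphenyl]ethan-1-one
Product: 3 1-[4,6-bis(benzyloxy)-2-hydroxy-3-iodophenyl]ethan-1-one
Conditions: N-iodosuccinimide (1.05 equiv), CF3CO2H (cat.), MeCN, 0 °C to rt
Reagents that add atoms: N-iodosuccinimide, O=C1CCC(=O)N1I
Why: Electrophilic aromatic iodination, in which both open positions are activated by three oxygens and C3, ortho to the free phenol and flanked by only one benzyloxy group, is the less hindered, so mono-iodination should occur there (the regiochemistry should be confirmed by HMBC before the material is carried on).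

Step 3
Reactants: 3 1-[4,6-bis(benzyloxy)-2-hydroxy-3-iodophenyl]ethan-1-one; 4 4-methoxybenzaldehyde
Product: 5 (E)-1-[4,6-bis(benzyloxy)-2-hydroxy-3-iodophenyl]-3-(4-methoxyphenyl)prop-2-en-1-one
Conditions: KOH (50% aq), EtOH–THF, rt
Reagents that add atoms: none
Why: Claisen–Schmidt condensation, in which the acetophenone enolate adds to the non-enolisable aldehyde and the aldol dehydrates to the (E)-enone, the aryl iodide and benzyl ethers being inert to aqueous alkali at room temperature.

Step 4
Reactants: 5 (E)-1-[4,6-bis(benzyloxy)-2-hydroxy-3-iodophenyl]-3-(4-methoxyphenyl)prop-2-en-1-one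
Product: 7 5,7-bis(benzyloxy)-8-iodo-2-(4-methoxyphenyl)-4H-chromen-4-one, via racemic 8-iodoflavanone 6 (not isolated)
Conditions: I2 (10 mol %), DMSO, 120 °C
Reagents that add atoms: none
Why: Iodine-catalysed oxidative cyclisation in DMSO, in which intramolecular oxa-Michael addition gives flavanone 6, α-iodination and loss of hydrogen iodide give the flavone, and DMSO reoxidises iodide to iodine, so the iodine that sat ortho to the phenol ends at C8.

Step 5
Reactants: 8 4-hydroxy-3-iodobenzaldehyde
Product: 9 4-(benzyloxy)-3-iodobenzaldehyde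
Conditions: BnBr, K2CO3, DMF, rt
Reagents that add atoms: benzyl bromide, BrCc1ccccc1
Why: Williamson etherification of an acidic para-formyl phenol, which should proceed cleanly at room temperature.

Step 6
Reactants: 9 4-(benzyloxy)-3-iodobenzaldehyde
Product: 10 4-(benzyloxy)-3-(4,4,5,5-tetramethyl-1,3,2-dioxaborolan-2-yl)benzaldehyde
Conditions: bis(pinacolato)diboron, PdCl2(dppf) (dppf = 1,1'-bis(diphenylphosphino)ferrocene), KOAc, 1,4-dioxane, 85 °C
Reagents that add atoms: bis(pinacolato)diboron, CC1(C)OB(OC1(C)C)B1OC(C)(C)C(C)(C)O1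
Why: Miyaura borylation, by oxidative addition of the aryl iodide to zerovalent palladium, acetate-assisted transmetalation with the diboron and reductive elimination, under which the aldehyde is a spectator.

Step 7
Reactants: 7 5,7-bis(benzyloxy)-8-iodo-2-(4-methoxyphenyl)-4H-chromen-4-one; 10 4-(benzyloxy)-3-(4,4,5,5-tetramethyl-1,3,2-dioxaborolan-2-yl)benzaldehyde
Product: 11 4-(benzyloxy)-3-[5,7-bis(benzyloxy)-2-(4-methoxyphenyl)-4-oxo-4H-chromen-8-yl]benzaldehyde
Conditions: Pd(OAc)2 (5 mol %), SPhos (2-dicyclohexylphosphino-2',6'-dimethoxybiphenyl, 10 mol %), K3PO4, toluene–H2O, 90 °C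
Reagents that add atoms: none
Why: Suzuki–Miyaura coupling, in which the electron-rich dialkylbiarylphosphine promotes oxidative addition at the hindered C8–iodine bond and reductive elimination to the tri-ortho-substituted biaryl, while the mild phosphate base spares the aldehyde and the chromone.

Step 8
Reactants: 11 4-(benzyloxy)-3-[5,7-bis(benzyloxy)-2-(4-methoxyphenyl)-4-oxo-4H-chromen-8-yl]benzaldehyde
Product: 12 5,7-bis(benzyloxy)-8-[2-(benzyloxy)-5-(hydroxymethyl)phenyl]-2-(4-methoxyphenyl)-4H-chromen-4-one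
Conditions: NaBH4, THF–MeOH, 0 °C
Reagents that add atoms: none
Why: Borohydride reduction, in which the aryl aldehyde is far more electrophilic than the vinylogous-ester carbonyl of the flavone, so a small excess of hydride at 0 °C should reduce it selectively to the benzylic alcohol.

Step 9
Reactants: 1 2,4,6-trihydroxyacetophenone
Product: 13 1-[2-hydroxy-4,6-bis(triisopropylsilyloxy)phenyl]ethan-1-one
Conditions: triisopropylsilyl chloride (2.1 equiv), imidazole, DMF, 0 °C to rt
Reagents that add atoms: triisopropylsilyl chloride, CC(C)[Si](Cl)(C(C)C)C(C)C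
Why: Silylation of phenols, in which the 4-OH and one 2-OH react and the remaining ortho-OH is then locked in a hydrogen bond to the acetyl group, so the reaction should stop at the bis-silyl ether.

Step 10
Reactants: 12 5,7-bis(benzyloxy)-8-[2-(benzyloxy)-5-(hydroxymethyl)phenyl]-2-(4-methoxyphenyl)-4H-chromen-4-one; 13 1-[2-hydroxy-4,6-bis(triisopropylsilyloxy)phenyl]ethan-1-one
Product: 14 8-[5-({2-acetyl-3,5-bis(triisopropylsilyloxy)phenoxy}methyl)-2-(benzyloxy)phenyl]-5,7-bis(benzyloxy)-2-(4-methoxyphenyl)-4H-chromen-4-one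
Conditions: PPh3, diisopropyl azodicarboxylate, THF, 0 °C to rt
Reagents that add atoms: none
Why: Mitsunobu etherification, in which the phenol, acidified by its ortho-acyl group, displaces the oxyphosphonium of the primary benzylic alcohol and joins the two halves under neutral conditions that the silyl ethers tolerate.

Step 11
Reactants: 14 8-[5-({2-acetyl-3,5-bis(triisopropylsilyloxy)phenoxy}methyl)-2-(benzyloxy)phenyl]-5,7-bis(benzyloxy)-2-(4-methoxyphenyl)-4H-chromen-4-one
Product: 16 8-[5-({2-(2-diazoacetyl)-3,5-bis(triisopropylsilyloxy)phenoxy}methyl)-2-(benzyloxy)phenyl]-5,7-bis(benzyloxy)-2-(4-methoxyphenyl)-4H-chromen-4-one, via trifluoroacetyl diketone 15 (not isolated)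
Conditions: LiN(SiMe3)2, THF, −78 °C; CF3CO2CH2CF3, −78 °C; aq NH4Cl; then MsN3, Et3N, H2O, MeCN, rt
Reagents that add atoms: methanesulfonyl azide, CS(=O)(=O)N=[N+]=[N-] (gives the two diazo nitrogens of 16); 2,2,2-trifluoroethyl trifluoroacetate, O=C(OCC(F)(F)F)C(F)(F)F (its trifluoroacetyl group is present in 15 only)
Why: Detrifluoroacetylative (Regitz-type) diazo transfer, in which the lithium enolate of the methyl ketone is C-trifluoroacetylated in a Claisen condensation and the activated diketone 15 accepts the diazo group from the sulfonyl azide with loss of the trifluoroacetyl group as its N-mesyl amide, the hindered silyl ethers and the non-enolisable flavone being left alone at −78 °C and under the mild amine conditions.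

Step 12
Reactants: 16 8-[5-({2-(2-diazoacetyl)-3,5-bis(triisopropylsilyloxy)phenoxy}methyl)-2-(benzyloxy)phenyl]-5,7-bis(benzyloxy)-2-(4-methoxyphenyl)-4H-chromen-4-one
Product: 17 5,7-bis(benzyloxy)-8-{2-(benzyloxy)-5-[(2S)-4-oxo-5,7-bis(triisopropylsilyloxy)chroman-2-yl]phenyl}-2-(4-methoxyphenyl)-4H-chromen-4-one
Conditions: Rh2(PTTL)4 [dirhodium tetrakis(N-phthaloyl-tert-leucinate)] (2 mol %, one enantiomer), CH2Cl2, 0 °C to rt, slow addition of 16
Reagents that add atoms: none
Why: Loss of N2 from 16 at the dirhodium core gives an electrophilic rhodium carbenoid at C3, which takes up one benzylic C–H bond of the O1–CH2–aryl ether in a concerted three-centre event and so forms the C2–C3 bond. The closest known reaction type is the cyclisation of 2-alkoxyphenyl α-diazoketones to 2-substituted chroman-4-ones under chiral dirhodium carboxylate catalysis. Ring C closes as a six-membered ring by 1,6-C–H insertion, with C3, C4, C4a, C8a, O1 and C2 as the ring atoms; the five-membered alternative is unavailable as an insertion because the atom in that position is O1, which bears no hydrogen. The new stereocentre C2 is set by the catalyst, whose phthalimido-walled pocket differentiates the two enantiotopic benzylic hydrogens, with the ligand hand chosen to give 2S. The step needs insertion to outrun attack of O1 on the carbenoid (oxonium ylide, then [1,2]-benzyl shift) and carbene dimerisation: the O1 lone pair is delocalised into the acyl-bearing ring and is weakly basic, the benzylic C–H bonds are made hydridic by O1 and by the para-benzyloxy group of ring B, the triisopropylsilyl ethers shield O5 and offer no activated C–H bond within reach, and slow addition keeps the diazo concentration low. The neutral aprotic medium also leaves C2 configurationally secure, since no phenoxide can form to open ring C.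

Step 13
Reactants: 17 5,7-bis(benzyloxy)-8-{2-(benzyloxy)-5-[(2S)-4-oxo-5,7-bis(triisopropylsilyloxy)chroman-2-yl]phenyl}-2-(4-methoxyphenyl)-4H-chromen-4-one
Product: 18 5,7-bis(benzyloxy)-8-{2-(benzyloxy)-5-[(2S)-5,7-dihydroxy-4-oxochroman-2-yl]phenyl}-2-(4-methoxyphenyl)-4H-chromen-4-one
Conditions: HF·pyridine, pyridine, THF, 0 °C to rt
Reagents that add atoms: none
Why: Fluoride-mediated cleavage of aryl silyl ethers, in which buffered HF·pyridine breaks both Si–O bonds without generating free phenoxide, so retro-oxa-Michael opening of ring C and loss of the C2 configuration are avoided and the benzyl ethers are untouched.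

Step 14
Reactants: 18 5,7-bis(benzyloxy)-8-{2-(benzyloxy)-5-[(2S)-5,7-dihydroxy-4-oxochroman-2-yl]phenyl}-2-(4-methoxyphenyl)-4H-chromen-4-one
Product: 19 (2S)-2,3-dihydropodocarpusflavone A, 8-{5-[(2S)-5,7-dihydroxy-4-oxochroman-2-yl]-2-hydroxyphenyl}-5,7-dihydroxy-2-(4-methoxyphenyl)-4H-chromen-4-one
Conditions: H2 (1 atm), 10% Pd/C, THF–MeOH, rt
Reagents that add atoms: none
Why: Catalytic hydrogenolysis of benzyl aryl ethers, which should cleave the three O–benzyl bonds at ambient pressure while the flavone C2=C3 bond, the flavanone carbonyl and the cyclic C2–O1 bond persist if the reaction is stopped at full debenzylation, C2 itself not being involved.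

**Compound list**

1 | 2,4,6-trihydroxyacetophenone | CC(=O)c1c(O)cc(O)cc1O | starting material
2 | 1-[2,4-bis(benzyloxy)-6-hydroxyphenyl]ethan-1-one | CC(=O)c1c(O)cc(OCc2ccccc2)cc1OCc1ccccc1 | intermediate
3 | 1-[4,6-bis(benzyloxy)-2-hydroxy-3-iodophenyl]ethan-1-one | CC(=O)c1c(O)c(I)c(OCc2ccccc2)cc1OCc1ccccc1 | intermediate
4 | 4-methoxybenzaldehyde | COc1ccc(C=O)cc1 | starting material
5 | (E)-1-[4,6-bis(benzyloxy)-2-hydroxy-3-iodophenyl]-3-(4-methoxyphenyl)prop-2-en-1-one | COc1ccc(/C=C/C(=O)c2c(O)c(I)c(OCc3ccccc3)cc2OCc2ccccc2)cc1 | intermediate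
6 | racemic 5,7-bis(benzyloxy)-8-iodo-2-(4-methoxyphenyl)chroman-4-one (not isolated) | COc1ccc(C2CC(=O)c3c(OCc4ccccc4)cc(OCc4ccccc4)c(I)c3O2)cc1 | intermediate
7 | 5,7-bis(benzyloxy)-8-iodo-2-(4-methoxyphenyl)-4H-chromen-4-one | COc1ccc(-c2cc(=O)c3c(OCc4ccccc4)cc(OCc4ccccc4)c(I)c3o2)cc1 | intermediate
8 | 4-hydroxy-3-iodobenzaldehyde | O=Cc1ccc(O)c(I)c1 | starting material
9 | 4-(benzyloxy)-3-iodobenzaldehyde | O=Cc1ccc(OCc2ccccc2)c(I)c1 | intermediate
10 | 4-(benzyloxy)-3-(4,4,5,5-tetramethyl-1,3,2-dioxaborolan-2-yl)benzaldehyde | O=Cc1ccc(OCc2ccccc2)c(B2OC(C)(C)C(C)(C)O2)c1 | intermediate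
11 | 4-(benzyloxy)-3-[5,7-bis(benzyloxy)-2-(4-methoxyphenyl)-4-oxo-4H-chromen-8-yl]benzaldehyde | COc1ccc(-c2cc(=O)c3c(OCc4ccccc4)cc(OCc4ccccc4)c(-c4cc(C=O)ccc4OCc4ccccc4)c3o2)cc1 | intermediate
12 | 5,7-bis(benzyloxy)-8-[2-(benzyloxy)-5-(hydroxymethyl)phenyl]-2-(4-methoxyphenyl)-4H-chromen-4-one | COc1ccc(-c2cc(=O)c3c(OCc4ccccc4)cc(OCc4ccccc4)c(-c4cc(CO)ccc4OCc4ccccc4)c3o2)cc1 | intermediate
13 | 1-[2-hydroxy-4,6-bis(triisopropylsilyloxy)phenyl]ethan-1-one | CC(=O)c1c(O)cc(O[Si](C(C)C)(C(C)C)C(C)C)cc1O[Si](C(C)C)(C(C)C)C(C)C | intermediate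
14 | 8-[5-({2-acetyl-3,5-bis(triisopropylsilyloxy)phenoxy}methyl)-2-(benzyloxy)phenyl]-5,7-bis(benzyloxy)-2-(4-methoxyphenyl)-4H-chromen-4-one | COc1ccc(-c2cc(=O)c3c(OCc4ccccc4)cc(OCc4ccccc4)c(-c4cc(COc5cc(O[Si](C(C)C)(C(C)C)C(C)C)cc(O[Si](C(C)C)(C(C)C)C(C)C)c5C(C)=O)ccc4OCc4ccccc4)c3o2)cc1 | intermediate
15 | 1-{2-[(4-(benzyloxy)-3-{5,7-bis(benzyloxy)-2-(4-methoxyphenyl)-4-oxo-4H-chromen-8-yl}phenyl)methoxy]-4,6-bis(triisopropylsilyloxy)phenyl}-4,4,4-trifluorobutane-1,3-dione (not isolated) | COc1ccc(-c2cc(=O)c3c(OCc4ccccc4)cc(OCc4ccccc4)c(-c4cc(COc5cc(O[Si](C(C)C)(C(C)C)C(C)C)cc(O[Si](C(C)C)(C(C)C)C(C)C)c5C(=O)CC(=O)C(F)(F)F)ccc4OCc4ccccc4)c3o2)cc1 | intermediate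
16 | 8-[5-({2-(2-diazoacetyl)-3,5-bis(triisopropylsilyloxy)phenoxy}methyl)-2-(benzyloxy)phenyl]-5,7-bis(benzyloxy)-2-(4-methoxyphenyl)-4H-chromen-4-one | COc1ccc(-c2cc(=O)c3c(OCc4ccccc4)cc(OCc4ccccc4)c(-c4cc(COc5cc(O[Si](C(C)C)(C(C)C)C(C)C)cc(O[Si](C(C)C)(C(C)C)C(C)C)c5C(=O)C=[N+]=[N-])ccc4OCc4ccccc4)c3o2)cc1 | intermediate
17 | 5,7-bis(benzyloxy)-8-{2-(benzyloxy)-5-[(2S)-4-oxo-5,7-bis(triisopropylsilyloxy)chroman-2-yl]phenyl}-2-(4-methoxyphenyl)-4H-chromen-4-one | COc1ccc(-c2cc(=O)c3c(OCc4ccccc4)cc(OCc4ccccc4)c(-c4cc([C@@H]5CC(=O)c6c(O[Si](C(C)C)(C(C)C)C(C)C)cc(O[Si](C(C)C)(C(C)C)C(C)C)cc6O5)ccc4OCc4ccccc4)c3o2)cc1 | intermediate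
18 | 5,7-bis(benzyloxy)-8-{2-(benzyloxy)-5-[(2S)-5,7-dihydroxy-4-oxochroman-2-yl]phenyl}-2-(4-methoxyphenyl)-4H-chromen-4-one | COc1ccc(-c2cc(=O)c3c(OCc4ccccc4)cc(OCc4ccccc4)c(-c4cc([C@@H]5CC(=O)c6c(O)cc(O)cc6O5)ccc4OCc4ccccc4)c3o2)cc1 | intermediate
19 | (2S)-2,3-dihydropodocarpusflavone A | COc1ccc(-c2cc(=O)c3c(O)cc(O)c(-c4cc([C@@H]5CC(=O)c6c(O)cc(O)cc6O5)ccc4O)c3o2)cc1 | target

**Totals**

Total step count: 14.
Longest linear sequence: 11 steps (steps 1, 2, 3, 4, 7, 8, 10, 11, 12, 13, 14; from 1 to 19).

**Steps most likely to fail**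

Step 12. The carbenoid may be intercepted by the lone pair of O1 (oxonium ylide, then Stevens [1,2]-benzyl shift to a benzofuranone), may dimerise, or may insert with poor discrimination between the two enantiotopic hydrogens. The fallback closes ring C at O1–C2 instead, by an organocatalytic oxa-Michael addition; it sets out from aldehyde 11 and ketone 13 and comes back at 17. Ketone 13 would be C-carboxylated through its dilithium derivative (LiN(SiMe3)2, THF, −78 °C, then di-tert-butyl dicarbonate) to tert-butyl 3-[2-hydroxy-4,6-bis(triisopropylsilyloxy)phenyl]-3-oxopropanoate F1. Knoevenagel condensation of F1 with 11 (piperidine, AcOH, benzene, reflux) would give the alkylidene β-keto ester F2. A bifunctional cinchona-alkaloid thiourea (the pseudoenantiomer that gives 2S; toluene, −25 °C) would then add the free phenol to the activated alkene to give the tert-butyl (2S)-flavanone-3-carboxylate F3. Warming F3 with TsOH in toluene would remove the tert-butyl ester with decarboxylation and give 17.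

Step 10. Activation of the hydrogen-bonded phenol may be too slow, so that the oxyphosphonium ion of the electron-rich benzylic alcohol ionises and alkylates the reduced azodicarboxylate or a ring carbon of the phloroglucinol unit instead of its oxygen. The fallback replaces the redox condensation by a Williamson alkylation; it sets out from alcohol 12 and phenol 13 and comes back at 14. Alcohol 12 would be converted (CBr4, PPh3, CH2Cl2, 0 °C) into 5,7-bis(benzyloxy)-8-[2-(benzyloxy)-5-(bromomethyl)phenyl]-2-(4-methoxyphenyl)-4H-chromen-4-one F4. The potassium phenoxide of 13 (K2CO3, acetone, 50 °C) would then displace bromide from F4 to give 14, the triisopropylsilyl ethers being expected to tolerate anhydrous carbonate.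

Step 7. Oxidative addition and transmetalation at the hindered, electron-rich C8 position may be slower than protodeboronation of boronate 10 and hydrodeiodination of 7. The fallback exchanges the roles of the partners, so that oxidative addition takes place at the unhindered, electron-poor iodide; it sets out from iodoflavone 7 and iodide 9 and comes back at 11. Iodoflavone 7 would be borylated with pinacolborane (PdCl2(MeCN)2, SPhos, Et3N, 1,4-dioxane, 80 °C) to 5,7-bis(benzyloxy)-2-(4-methoxyphenyl)-8-(4,4,5,5-tetramethyl-1,3,2-dioxaborolan-2-yl)-4H-chromen-4-one F5. Coupling of F5 with 9 (Pd(PPh3)4, K2CO3, DMF–H2O, 80 °C) would give 11.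

**Further compounds**

F1 | step 12 | tert-butyl 3-[2-hydroxy-4,6-bis(triisopropylsilyloxy)phenyl]-3-oxopropanoate | CC(C)(C)OC(=O)CC(=O)c1c(O)cc(O[Si](C(C)C)(C(C)C)C(C)C)cc1O[Si](C(C)C)(C(C)C)C(C)C
F2 | step 12 | tert-butyl 3-{4-(benzyloxy)-3-[5,7-bis(benzyloxy)-2-(4-methoxyphenyl)-4-oxo-4H-chromen-8-yl]phenyl}-2-[2-hydroxy-4,6-bis(triisopropylsilyloxy)benzoyl]prop-2-enoate (alkene isomers) | COc1ccc(-c2cc(=O)c3c(OCc4ccccc4)cc(OCc4ccccc4)c(-c4cc(C=C(C(=O)OC(C)(C)C)C(=O)c5c(O)cc(O[Si](C(C)C)(C(C)C)C(C)C)cc5O[Si](C(C)C)(C(C)C)C(C)C)ccc4OCc4ccccc4)c3o2)cc1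
F3 | step 12 | tert-butyl (2S)-2-{4-(benzyloxy)-3-[5,7-bis(benzyloxy)-2-(4-methoxyphenyl)-4-oxo-4H-chromen-8-yl]phenyl}-4-oxo-5,7-bis(triisopropylsilyloxy)chromane-3-carboxylate (C3 epimers) | COc1ccc(-c2cc(=O)c3c(OCc4ccccc4)cc(OCc4ccccc4)c(-c4cc([C@@H]5C(C(=O)OC(C)(C)C)C(=O)c6c(O[Si](C(C)C)(C(C)C)C(C)C)cc(O[Si](C(C)C)(C(C)C)C(C)C)cc6O5)ccc4OCc4ccccc4)c3o2)cc1
F4 | step 10 | 5,7-bis(benzyloxy)-8-[2-(benzyloxy)-5-(bromomethyl)phenyl]-2-(4-methoxyphenyl)-4H-chromen-4-one | COc1ccc(-c2cc(=O)c3c(OCc4ccccc4)cc(OCc4ccccc4)c(-c4cc(CBr)ccc4OCc4ccccc4)c3o2)cc1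
F5 | step 7 | 5,7-bis(benzyloxy)-2-(4-methoxyphenyl)-8-(4,4,5,5-tetramethyl-1,3,2-dioxaborolan-2-yl)-4H-chromen-4-one | COc1ccc(-c2cc(=O)c3c(OCc4ccccc4)cc(OCc4ccccc4)c(B4OC(C)(C)C(C)(C)O4)c3o2)cc1
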